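Labdane numbering is used (ring A = C1–C5 + C10, ring B = C5–C10). Retrosynthetic cuts: the allyl ester and C13=C14 (Horner–Wadsworth–Emmons), C8=C17 (Wittig), then the C4–C5 bond of ring A together with the C19–H bond (reductive Heck), C3–C4 (Suzuki–Miyaura), and C10–C1 plus C9–C11 (conjugate addition–allylation).
Forward: ring B is bought as a cyclohexenone and receives the C9 chain, the C10 quaternary centre and the ring A tether. Ring A is closed last, by a 6-exo reductive Heck cyclisation of the C5 enol triflate onto a 2-(alkoxymethyl)allyl terminus. Methylene, acetate and enoic acid are finished afterwards.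
Enabling feature: C4 is a quaternary ring A carbon bonded directly to ring B carbon C5, carrying a methyl (C19) cis to the C10 methyl and a CH2O arm (C18). Syn addition of a C5 alkenylpalladium across C4=C19 builds exactly this carbon, and the neopentyl C19–Pd (no β-hydrogen) is reduced to the methyl.
The C5=C6 bond left in ring B by the Heck step is the handle for the trans ring fusion (hydrogen delivered to the α face).
Stereochemistry: a CBS-set carbinol at C8 (later erased as C8=O, then C8=CH2) directs C9; C9 directs C10; C10 directs C4 (tether on the α face, palladium on the β face); the two axial methyls direct C5. The 13E geometry comes from the olefination.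

Key step: step 10

Remark: normal labdane series throughout (5α-H, 9α-H, 10β-CH3; C18 = 4α-CH2O, C19 = 4β-CH3); TBS = tert-butyldimethylsilyl, THP = oxan-2-yl. Compounds 14 and 16–23 are mixtures of two epimers at the THP acetal carbon, which is removed in step 15.

Step 1
Reactants: 1 1,4-dioxaspiro[4.5]dec-6-en-8-one
Product: 2 (R)-1,4-dioxaspiro[4.5]dec-6-en-8-ol
Conditions: (S)-2-methyl-CBS-oxazaborolidine (10 mol %), catecholborane (1.5 equiv), toluene, −78 °C; aq. NaOH work-up
Reagents that add atoms: none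
Why: Corey–Bakshi–Shibata reduction, in which the oxazaborolidine–borane complex delivers hydride to one carbonyl face with the alkenyl arm acting as the large group, should give the (R)-allylic alcohol by clean 1,2-reduction.

Step 2
Reactants: 2 (R)-1,4-dioxaspiro[4.5]dec-6-en-8-ol
Product: 3 (R)-tert-butyl(1,4-dioxaspiro[4.5]dec-6-en-8-yloxy)dimethylsilane
Conditions: TBSCl, imidazole, DMF, rt
Reagents that add atoms: tert-butyldimethylsilyl chloride CC(C)(C)[Si](C)(C)Cl
Why: Imidazole-promoted silylation of a secondary allylic alcohol; no stereocentre is touched.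

Step 3
Reactants: 3 (R)-tert-butyl(1,4-dioxaspiro[4.5]dec-6-en-8-yloxy)dimethylsilane
Product: 4 (R)-4-[(tert-butyldimethylsilyl)oxy]cyclohex-2-en-1-one
Conditions: PPTS (cat.), acetone/H2O, 50 °C
Reagents that add atoms: water O
Why: Acid-catalysed ketal hydrolysis unmasks the carbonyl at the former spiro carbon, so the enone is transposed and the silyloxy carbon becomes C4 of a cyclohex-2-enone, while the secondary TBS ether survives the buffered acid.

Step 4
Reactants: 4 (R)-4-[(tert-butyldimethylsilyl)oxy]cyclohex-2-en-1-one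
Product: 5 (R)-4-[(tert-butyldimethylsilyl)oxy]-2-iodocyclohex-2-en-1-one
Conditions: I2, pyridine, CH2Cl2, 0 °C → rt
Reagents that add atoms: iodine II
Why: Baylis–Hillman-type α-iodination of an enone (conjugate addition of pyridine, iodination of the enolate, loss of pyridine) places iodine only at C2.

Step 5
Reactants: 5 (R)-4-[(tert-butyldimethylsilyl)oxy]-2-iodocyclohex-2-en-1-one
Product: 6 (R)-4-[(tert-butyldimethylsilyl)oxy]-2-methylcyclohex-2-en-1-one
Conditions: SnMe4, Pd2(dba)3 (2.5 mol %), AsPh3 (10 mol %), CuI (10 mol %), NMP, 70 °C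
Reagents that add atoms: tetramethylstannane C[Sn](C)(C)C
Why: Stille cross-coupling of an α-iodoenone (AsPh3/CuI acceleration) installs the C2 methyl under neutral conditions that spare the base-sensitive γ-silyloxy enone.

Step 6
Reactants: 6 (R)-4-[(tert-butyldimethylsilyl)oxy]-2-methylcyclohex-2-en-1-one; 7 2-(2-bromoethyl)-2-methyl-1,3-dioxolane; 8 allyl bromide
Product: 11 (2R,3R,4R)-4-[(tert-butyldimethylsilyl)oxy]-2-methyl-3-[2-(2-methyl-1,3-dioxolan-2-yl)ethyl]-2-(prop-2-en-1-yl)cyclohexan-1-one, via Grignard reagent 9 (not isolated), via bromomagnesium enolate 10 (not isolated)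
Conditions: 7, Mg, THF, rt; then CuBr·SMe2 (10 mol %), 6, THF, −40 °C; then 8, DMPU, −40 °C → rt
Reagents that add atoms: none
Why: Three-component conjugate addition–enolate alkylation, in which the copper-catalysed Grignard addition occurs anti to the γ-OTBS group (sets C9) and C-allylation of the enolate occurs anti to the new C9 chain (sets the quaternary C10 with methyl cis to the chain).

Step 7
Reactants: 12 2-bromoprop-2-en-1-ol; 13 3,4-dihydro-2H-pyran
Product: 14 2-[(2-bromoprop-2-en-1-yl)oxy]oxane
Conditions: PPTS (cat.), CH2Cl2, rt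
Reagents that add atoms: none
Why: Acid-catalysed THP protection; unlike an allylic ester, the resulting allylic acetal ether is not ionised by zerovalent palladium in steps 8 and 10.

Step 8
Reactants: 11 (2R,3R,4R)-4-[(tert-butyldimethylsilyl)oxy]-2-methyl-3-[2-(2-methyl-1,3-dioxolan-2-yl)ethyl]-2-(prop-2-en-1-yl)cyclohexan-1-one; 14 2-[(2-bromoprop-2-en-1-yl)oxy]oxane
Product: 16 (2R,3R,4R)-4-[(tert-butyldimethylsilyl)oxy]-2-methyl-3-[2-(2-methyl-1,3-dioxolan-2-yl)ethyl]-2-{4-[(oxan-2-yloxy)methyl]pent-4-en-1-yl}cyclohexan-1-one, via trialkylborane 15 (not isolated)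
Conditions: 9-BBN, THF, 0 °C → rt; then 14, PdCl2(dppf) (5 mol %), aq. K3PO4, DMF, rt → 50 °C
Reagents that add atoms: none
Why: 9-BBN hydroborates the monosubstituted allyl alkene faster than it reduces the hindered α-quaternary ketone, and the B-alkyl Suzuki–Miyaura coupling with the alkenyl bromide joins C3 to C4 without touching a stereocentre.

Step 9
Reactants: 16 (2R,3R,4R)-4-[(tert-butyldimethylsilyl)oxy]-2-methyl-3-[2-(2-methyl-1,3-dioxolan-2-yl)ethyl]-2-{4-[(oxan-2-yloxy)methyl]pent-4-en-1-yl}cyclohexan-1-one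
Product: 18 (4R,5R,6R)-4-[(tert-butyldimethylsilyl)oxy]-6-methyl-5-[2-(2-methyl-1,3-dioxolan-2-yl)ethyl]-6-{4-[(oxan-2-yloxy)methyl]pent-4-en-1-yl}cyclohex-1-en-1-yl trifluoromethanesulfonate, via potassium enolate 17 (not isolated)
Conditions: KN(SiMe3)2, THF, −78 °C; then PhNTf2, −78 → 0 °C
Reagents that add atoms: N-phenylbis(trifluoromethanesulfonimide) O=S(=O)(N(c1ccccc1)S(=O)(=O)C(F)(F)F)C(F)(F)F
Why: Enolate O-triflation, where deprotonation can only occur at C6 because C10 is quaternary, so a single enol triflate (C5=C6) should form.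

Step 10
Reactants: 18 (4R,5R,6R)-4-[(tert-butyldimethylsilyl)oxy]-6-methyl-5-[2-(2-methyl-1,3-dioxolan-2-yl)ethyl]-6-{4-[(oxan-2-yloxy)methyl]pent-4-en-1-yl}cyclohex-1-en-1-yl trifluoromethanesulfonate
Product: 19 8α-(TBSO)-18-(THPO)-14,15,17-trinorlabd-5-en-13-one ethylene ketal
Conditions: Pd(OAc)2 (10 mol %), PPh3 (25 mol %), HCO2Na (1.5 equiv), Et4NCl (1 equiv), DMF, 80 °C
Reagents that add atoms: none
Why: Oxidative addition of zerovalent palladium into the C5–OTf bond gives an alkenylpalladium that adds syn across the 1,1-disubstituted C4=C19 alkene (C4–C5 bond formed, palladium transferred to C19), and the neopentyl C19–Pd species, which has no β-hydrogen, takes up formate, loses CO2 and reductively eliminates C19–H. The closest known reaction type is the reductive Heck reaction (cyclisation with hydride capture) of alkenyl triflates and aryl halides onto 1,1-disubstituted alkenes, a standard way to quaternary carbons. Ring A closes in the 6-exo-trig mode, preferred over 7-endo because the unsubstituted alkene terminus takes palladium and the substituted one takes carbon. The one new stereocentre, C4, is controlled by C10: with the C10 methyl axial on the β face (ring B is held by the equatorial C8 silyloxy group and C9 chain), the C1–C3 tether leaves C10 on the α side, so C4 can reach C5 only from below while palladium sits above, and an in-plane approach is blocked by the C6 hydrogen; C19 therefore ends on the β face (axial, cis to the C10 methyl) and the CH2OTHP arm in the equatorial 4α position. The selectivity needed is cyclisation before formate reduction of the alkenylpalladium and hydride capture before 3-exo attack of the neopentylpalladium on C5=C6; the intramolecular six-membered geometry, the sparingly soluble HCO2Na and the chloride additive are meant to secure this.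

Step 11
Reactants: 19 8α-(TBSO)-18-(THPO)-14,15,17-trinorlabd-5-en-13-one ethylene ketal
Product: 20 8α-(TBSO)-18-(THPO)-14,15,17-trinorlabdan-13-one ethylene ketal
Conditions: Mn(dpm)3 (10 mol %), PhSiH3, t-BuOOH, i-PrOH, rt
Reagents that add atoms: none
Why: Metal-hydride hydrogen-atom-transfer hydrogenation, in which H-atom transfer to C6 gives the tertiary C5 radical that takes its hydrogen on the α face, opposite the axial C4 and C10 methyls, to give the thermodynamically preferred trans-fused decalin (5α-H).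

Step 12
Reactants: 20 8α-(TBSO)-18-(THPO)-14,15,17-trinorlabdan-13-one ethylene ketal
Product: 21 8α-hydroxy-18-(THPO)-14,15,17-trinorlabdan-13-one ethylene ketal
Conditions: TBAF, THF, rt → 40 °C
Reagents that add atoms: none
Why: Fluoride cleavage of the silyl ether, to which the THP acetal and the dioxolane are inert, so the C8 hydroxyl is freed while the C13 carbonyl stays masked.

Step 13
Reactants: 21 8α-hydroxy-18-(THPO)-14,15,17-trinorlabdan-13-one ethylene ketal
Product: 22 18-(THPO)-14,15,17-trinorlabdane-8,13-dione 13-ethylene ketal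
Conditions: Dess–Martin periodinane, NaHCO3, CH2Cl2, rt
Reagents that add atoms: none
Why: Buffered Dess–Martin oxidation of the secondary alcohol; C9, now α to the ketone, already carries its chain in the equatorial, thermodynamically preferred 9β orientation.

Step 14
Reactants: 22 18-(THPO)-14,15,17-trinorlabdane-8,13-dione 13-ethylene ketal
Product: 23 18-(THPO)-14,15-dinorlabd-8(17)-en-13-one ethylene ketal
Conditions: Ph3PCH3Br, KOtBu, toluene, rt → 60 °C
Reagents that add atoms: methyltriphenylphosphonium bromide [Br-].C[P+](c1ccccc1)(c1ccccc1)c1ccccc1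
Why: Wittig methylenation of the hindered C8 ketone with the non-stabilised ylide, with no ester in the molecule at this stage and any enolisation at C9 returning the more stable equatorial chain.

Step 15
Reactants: 23 18-(THPO)-14,15-dinorlabd-8(17)-en-13-one ethylene ketal
Product: 24 18-hydroxy-14,15-dinorlabd-8(17)-en-13-one
Conditions: p-TsOH·H2O (10 mol %), acetone/H2O, 40 °C
Reagents that add atoms: water O
Why: Mild aqueous acid hydrolyses both acetals (THP ether and dioxolane) in one operation, under conditions too weak to isomerise the 1,1-disubstituted exocyclic alkene.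

Step 16
Reactants: 24 18-hydroxy-14,15-dinorlabd-8(17)-en-13-one
Product: 25 18-acetoxy-14,15-dinorlabd-8(17)-en-13-one
Conditions: Ac2O, pyridine, DMAP (cat.), CH2Cl2, rt
Reagents that add atoms: acetic anhydride CC(=O)OC(C)=O
Why: DMAP-catalysed acetylation of the only hydroxyl group.

Step 17
Reactants: 25 18-acetoxy-14,15-dinorlabd-8(17)-en-13-one; 26 allyl 2-(diethoxyphosphoryl)acetate
Product: 28 allyl 18-acetoxylabda-8(17),13E-dien-15-oate, via sodium phosphonate carbanion 27 (not isolated)
Conditions: NaH, 26 (slight excess over NaH), THF, 0 °C; then 25, rt → 50 °C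
Reagents that add atoms: none
Why: Horner–Wadsworth–Emmons olefination of the methyl ketone with the stabilised phosphonate anion should give mainly the (E)-trisubstituted enoate, the minor Z isomer being removed by chromatography, and the weakly basic anion should leave the acetate alone.

Step 18
Reactants: 28 allyl 18-acetoxylabda-8(17),13E-dien-15-oate
Product: 29 18-acetoxylabda-8(17),13E-dien-15-oic acid
Conditions: Pd(PPh3)4 (5 mol %), morpholine, THF, rt
Reagents that add atoms: none
Why: Tsuji–Trost deallylation, in which zerovalent palladium ionises the allyl ester and morpholine traps the π-allyl cation, frees the acid under neutral conditions that leave the acetate and both alkenes untouched.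

Compound list
1 | 1,4-dioxaspiro[4.5]dec-6-en-8-one | O=C1C=CC2(CC1)OCCO2 | starting material
2 | (R)-1,4-dioxaspiro[4.5]dec-6-en-8-ol | O[C@H]1C=CC2(OCCO2)CC1 | intermediate
3 | (R)-tert-butyl(1,4-dioxaspiro[4.5]dec-6-en-8-yloxy)dimethylsilane | CC(C)(C)[Si](C)(C)O[C@H]1C=CC2(OCCO2)CC1 | intermediate
4 | (R)-4-[(tert-butyldimethylsilyl)oxy]cyclohex-2-en-1-one | CC(C)(C)[Si](C)(C)O[C@H]1C=CC(=O)CC1 | intermediate
5 | (R)-4-[(tert-butyldimethylsilyl)oxy]-2-iodocyclohex-2-en-1-one | CC(C)(C)[Si](C)(C)O[C@H]1C=C(I)C(=O)CC1 | intermediate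
6 | (R)-4-[(tert-butyldimethylsilyl)oxy]-2-methylcyclohex-2-en-1-one | CC(C)(C)[Si](C)(C)O[C@H]1C=C(C)C(=O)CC1 | intermediate
7 | 2-(2-bromoethyl)-2-methyl-1,3-dioxolane | CC1(CCBr)OCCO1 | starting material
8 | allyl bromide (3-bromoprop-1-ene) | C=CCBr | starting material
9 | [2-(2-methyl-1,3-dioxolan-2-yl)ethyl]magnesium bromide | CC1(CC[Mg]Br)OCCO1 | intermediate
10 | bromomagnesium enolate of (3R,4R)-4-(TBSO)-2-methyl-3-[2-(2-methyl-1,3-dioxolan-2-yl)ethyl]cyclohexan-1-one | Br[Mg]OC1=C(C)[C@@H](CCC2(C)OCCO2)[C@H](O[Si](C)(C)C(C)(C)C)CC1 | intermediate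
11 | (2R,3R,4R)-4-[(tert-butyldimethylsilyl)oxy]-2-methyl-3-[2-(2-methyl-1,3-dioxolan-2-yl)ethyl]-2-(prop-2-en-1-yl)cyclohexan-1-one | O=C1[C@](C)(CC=C)[C@@H](CCC2(C)OCCO2)[C@H](O[Si](C)(C)C(C)(C)C)CC1 | intermediate
12 | 2-bromoprop-2-en-1-ol | C=C(Br)CO | starting material
13 | 3,4-dihydro-2H-pyran | C1=COCCC1 | starting material
14 | 2-[(2-bromoprop-2-en-1-yl)oxy]oxane | C=C(Br)COC1CCCCO1 | intermediate
15 | 9-BBN adduct of 11 at the allyl terminus (B-alkyl-9-borabicyclo[3.3.1]nonane) | O=C1[C@](C)(CCCB2C3CCCC2CCC3)[C@@H](CCC4(C)OCCO4)[C@H](O[Si](C)(C)C(C)(C)C)CC1 | intermediate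
16 | (2R,3R,4R)-4-[(tert-butyldimethylsilyl)oxy]-2-methyl-3-[2-(2-methyl-1,3-dioxolan-2-yl)ethyl]-2-{4-[(oxan-2-yloxy)methyl]pent-4-en-1-yl}cyclohexan-1-one | O=C1[C@](C)(CCCC(=C)COC2CCCCO2)[C@@H](CCC3(C)OCCO3)[C@H](O[Si](C)(C)C(C)(C)C)CC1 | intermediate
17 | potassium enolate of 16 (C5–O, C5=C6) | [K+].[O-]C1=CC[C@@H](O[Si](C)(C)C(C)(C)C)[C@H](CCC2(C)OCCO2)[C@@]1(C)CCCC(=C)COC1CCCCO1 | intermediate
18 | (4R,5R,6R)-4-[(tert-butyldimethylsilyl)oxy]-6-methyl-5-[2-(2-methyl-1,3-dioxolan-2-yl)ethyl]-6-{4-[(oxan-2-yloxy)methyl]pent-4-en-1-yl}cyclohex-1-en-1-yl trifluoromethanesulfonate | O=S(=O)(OC1=CC[C@@H](O[Si](C)(C)C(C)(C)C)[C@H](CCC2(C)OCCO2)[C@@]1(C)CCCC(=C)COC1CCCCO1)C(F)(F)F | intermediate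
19 | 8α-(TBSO)-18-(THPO)-14,15,17-trinorlabd-5-en-13-one ethylene ketal (4β,10β-dimethyl, 4α-CH2OTHP, Δ5) | C1CCC(OC[C@]2(C)CCC[C@@]3(C)C2=CC[C@@H](O[Si](C)(C)C(C)(C)C)[C@@H]3CCC2(C)OCCO2)OC1 | intermediate
20 | 8α-(TBSO)-18-(THPO)-14,15,17-trinorlabdan-13-one ethylene ketal (5α-H, trans-decalin) | C1CCC(OC[C@]2(C)CCC[C@@]3(C)[C@H]2CC[C@@H](O[Si](C)(C)C(C)(C)C)[C@@H]3CCC2(C)OCCO2)OC1 | intermediate
21 | 8α-hydroxy-18-(THPO)-14,15,17-trinorlabdan-13-one ethylene ketal | C1CCC(OC[C@]2(C)CCC[C@@]3(C)[C@H]2CC[C@@H](O)[C@@H]3CCC2(C)OCCO2)OC1 | intermediate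
22 | 18-(THPO)-14,15,17-trinorlabdane-8,13-dione 13-ethylene ketal | C1CCC(OC[C@]2(C)CCC[C@@]3(C)[C@H]2CCC(=O)[C@@H]3CCC2(C)OCCO2)OC1 | intermediate
23 | 18-(THPO)-14,15-dinorlabd-8(17)-en-13-one ethylene ketal | C1CCC(OC[C@]2(C)CCC[C@@]3(C)[C@H]2CCC(=C)[C@@H]3CCC2(C)OCCO2)OC1 | intermediate
24 | 18-hydroxy-14,15-dinorlabd-8(17)-en-13-one | OC[C@]1(C)CCC[C@@]2(C)[C@H]1CCC(=C)[C@@H]2CCC(C)=O | intermediate
25 | 18-acetoxy-14,15-dinorlabd-8(17)-en-13-one | CC(=O)OC[C@]1(C)CCC[C@@]2(C)[C@H]1CCC(=C)[C@@H]2CCC(C)=O | intermediate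
26 | allyl 2-(diethoxyphosphoryl)acetate | C=CCOC(=O)CP(=O)(OCC)OCC | starting material
27 | sodium salt of 26 (phosphonate carbanion) | [Na+].C=CCOC(=O)[CH-]P(=O)(OCC)OCC | intermediate
28 | allyl 18-acetoxylabda-8(17),13E-dien-15-oate | CC(=O)OC[C@]1(C)CCC[C@@]2(C)[C@H]1CCC(=C)[C@@H]2CC/C(C)=C/C(=O)OCC=C | intermediate
29 | 18-acetoxylabda-8(17),13E-dien-15-oic acid | CC(=O)OC[C@]1(C)CCC[C@@]2(C)[C@H]1CCC(=C)[C@@H]2CC/C(C)=C/C(=O)O | target

Total step count: 18. Longest linear sequence: 17 steps (1 to 29 through steps 1–6 and 8–18); step 7 is a one-step side branch.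

Steps most likely to fail

Step 10. The alkenylpalladium may be reduced by formate before the 6-exo insertion, which has to build a syn-axial contact between C19 and the C10 methyl and may therefore be slow. The neopentylpalladium may also escape by 3-exo carbopalladation of C5=C6. The fallback sets out from 6 and comes back at 20 by the classical annulation sequence. The copper-catalysed addition of Grignard reagent 9 is repeated and enolate 10 is intercepted with 2-(trimethylsilyl)pent-1-en-3-one to give the α-silyl 1,5-diketone F1. KOH in MeOH removes silicon and closes ring A by aldol condensation (Robinson annulation) to the 4-methyl-Δ4-3-ketone F2. Li/NH3 reduction, which sets the trans ring fusion, with capture of the C4 enolate by monomeric formaldehyde from the α face, gives the 4α-hydroxymethyl-4β-methyl 3-ketone F3. Dihydropyran 13 with PPTS gives the THP ether F4. The tosylhydrazone F5 (TsNHNH2, EtOH) is then reduced with catecholborane and NaOAc, which removes the C3 carbonyl and gives 20.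

Step 6. C-allylation of the hindered, fully substituted magnesium enolate may be slow, so that proton transfer and O-allylation compete, and anti selectivity at C10 may be incomplete. The fallback sets out from 6 and comes back at 11. After the same conjugate addition, enolate 10 is O-acylated with allyl chloroformate to the allyl enol carbonate F6. A Tsuji decarboxylative allylation (Pd(PPh3)4, THF) then transfers the allyl group to C10 within a π-allylpalladium–enolate ion pair, again anti to the C9 chain, to give 11.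

Step 1. Enantioselection in the hydride delivery may be insufficient, because the two flanks of the carbonyl group (CH=CH and CH2CH2) differ only moderately in size, and every later stereocentre is relayed from this one. The fallback sets out from 1 and comes back at 2. Luche reduction (NaBH4, CeCl3, MeOH) gives the racemic allylic alcohol F7. Lipase-catalysed acylation with vinyl acetate (Burkholderia cepacia lipase) is expected, by the usual (R)-preference of lipases for secondary alcohols, to convert the (R)-enantiomer into the (R)-acetate F8. This is separated from the unreacted (S)-alcohol and methanolysed (K2CO3, MeOH) to 2.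

Further compounds
F1 | step 10 | (2R,3R,4R)-4-(TBSO)-2-methyl-3-[2-(2-methyl-1,3-dioxolan-2-yl)ethyl]-2-[3-oxo-2-(trimethylsilyl)pentyl]cyclohexan-1-one | O=C1[C@](C)(CC([Si](C)(C)C)C(=O)CC)[C@@H](CCC2(C)OCCO2)[C@H](O[Si](C)(C)C(C)(C)C)CC1
F2 | step 10 | 8α-(TBSO)-14,15,17,18-tetranorlabd-4-ene-3,13-dione 13-ethylene ketal | CC1=C2CC[C@@H](O[Si](C)(C)C(C)(C)C)[C@H](CCC3(C)OCCO3)[C@@]2(C)CCC1=O
F3 | step 10 | 8α-(TBSO)-18-hydroxy-14,15,17-trinorlabdane-3,13-dione 13-ethylene ketal | OC[C@]1(C)C(=O)CC[C@@]2(C)[C@H]1CC[C@@H](O[Si](C)(C)C(C)(C)C)[C@@H]2CCC1(C)OCCO1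
F4 | step 10 | 8α-(TBSO)-18-(THPO)-14,15,17-trinorlabdane-3,13-dione 13-ethylene ketal | C1CCC(OC[C@]2(C)C(=O)CC[C@@]3(C)[C@H]2CC[C@@H](O[Si](C)(C)C(C)(C)C)[C@@H]3CCC2(C)OCCO2)OC1
F5 | step 10 | 3-(4-methylbenzenesulfonyl)hydrazone of F4 | C1CCC(OC[C@]2(C)C(=NNS(=O)(=O)c4ccc(C)cc4)CC[C@@]3(C)[C@H]2CC[C@@H](O[Si](C)(C)C(C)(C)C)[C@@H]3CCC2(C)OCCO2)OC1
F6 | step 6 | allyl (3R,4R)-4-(TBSO)-2-methyl-3-[2-(2-methyl-1,3-dioxolan-2-yl)ethyl]cyclohex-1-en-1-yl carbonate | C=CCOC(=O)OC1=C(C)[C@@H](CCC2(C)OCCO2)[C@H](O[Si](C)(C)C(C)(C)C)CC1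
F7 | step 1 | rac-1,4-dioxaspiro[4.5]dec-6-en-8-ol | OC1C=CC2(OCCO2)CC1
F8 | step 1 | (R)-1,4-dioxaspiro[4.5]dec-6-en-8-yl acetate | CC(=O)O[C@H]1C=CC2(OCCO2)CC1
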